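(The numbers of this flask were set for the occasion; the rest is arithmetic.)

**The charge.** 3.60 µM of enzyme is charged to each flask, and the zero of my scale is impurity equal to that charge, the equivalence point of the titration in step 2. Impurity to enzyme is 0.694 on Tuesday's, 2.08 on Friday's and 6.11 on Sunday's, so impurity is the limiting reagent of that step on Tuesday's, and enzyme on the other two.

the same everywhere: substrate 36 mM; enzyme 0.01 mol%; time 50 min
- Tuesday's: impurity 2.5 µM
- Friday's: impurity 7.5 µM
- Sunday's: impurity 22 µM

    substrate + enzyme → target + enzyme, rate k1*[substrate]^2.5*[enzyme]/(1 + ([substrate]/Kh1)^2.5) (Kh1 = 36.3 mM, k1 = 1.95 × 10⁵ /M².5/s)
    enzyme + impurity → spent catalyst (k2 = 2730 /M/s)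

* which of these there is most of at the end, counted by the substrate in it, Tuesday's (target / substrate)
* which of these there is most of at the end, counted by the substrate in it, Friday's (target / substrate)
* which of these there is most of at the end, counted by the substrate in it, Sunday's (target / substrate)
* how much there is at the end of the one of these that leads, in percent of the substrate charged: Tuesday's
* how much there is at the end of the one of these that leads, in percent of the substrate charged: Friday's
* how much there is at the end of the one of these that leads, in percent of the substrate charged: Sunday's

**Tuesday's flask.** Subtraction leaves 1.10 µM of enzyme working. Each enzyme starts at 24.2 /s, so over 50 min the survivors at starting speed amount to about twice the substrate charge. Speed falls with substrate, so I commit to target leading, without a figure.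

**The ration.** On Friday's and Sunday's, the logarithm of impurity falls at the second rate constant times enzyme. The time-integral of enzyme is therefore ln(impurity charged / impurity left) over that constant, with impurity left being charge minus enzyme charge. Multiplied by the starting speed and divided by the substrate charge, this gives 16.1% on Friday's and 4.40% on Sunday's. That is the ration, the share of the substrate charge turned over before impurity ends the enzyme, at starting speed. Speed falls as substrate falls, so I read it as a ceiling on target, and substrate leads in both flasks.

**Not to touch.** Leave the clock alone on Friday's: the enzyme's life at the impurity charged, 0.814 min, is far shorter than the run.

**The forecast.** It has target at 73.6% on Tuesday's, then substrate at 85.5% on Friday's and substrate at 95.7% on Sunday's, because the heavier charges “kill it all within minutes”. My ceiling leaves Friday's at least 83.9% substrate, less than the forecast's figure.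

**The result.** The flasks give 73.6% target on Tuesday's, 85.5% substrate on Friday's and 95.7% substrate on Sunday's, the forecast's figures. Half of Friday's turnover up to 50 min is done by 0.782 min, and at 500 min target still stands at 14.5%, against a ration of 16.1%. The neighbour of Friday's charged with 22 mM of substrate keeps the same impurity, and its ration is 6.29%; that flask ends with 5.93% target.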